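Take the ratio of two round times of the catalyst in this flask, the one already followed and now asked about.

- zeta: starting material 0.050 M; second substrate 0.025 M; free enzyme 31 µM; the very flask that is asked about, followed so far
- flask: starting material 0.050 M; second substrate 0.0250 M; free enzyme 31 µM

zeta run (percent of the starting material charged)

| time / h | target / % |
|---|---|
| 10.0 | 18.8 |
| 20.0 | 34.2 |
| 30.0 | 47.4 |
| 40.0 | 47.8 |
| 50.0 | 48.5 |

(standard deviation of a reading: 1 percentage point)

* apparent order in free enzyme when 5.0 % of the starting material are converted (percent change of the rate of making target for one percent more free enzyme charged)
* apparent order in second substrate when 5.0 % of the starting material are converted (percent change of the rate of making target for one percent more second substrate charged)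

- candidate steps: starting material + free enzyme <-> first complex; first complex <-> loaded enzyme + first product; second substrate + loaded enzyme <-> second complex; second complex -> free enzyme + target; free enzyme <-> dormant form
- no earlier run changes the charge of free enzyme; that part of a forecast is a guess
- no earlier run changes the charge of second substrate; that part of a forecast is a guess

Divide the free enzyme charged by the rate of making target over the first 10.0 h. This gives 1.98 min, the round time, or turnover time. Between 20.0 h and 30.0 h the same division gives 2.82 min, longer by a factor of 1.42. Halfway through these two intervals, the target readings, taken as one second substrate used per target, put [second substrate] near 81.2 % and 18.4 % of its charge.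

With the rest of the round held fixed, waiting for second substrate stretches in inverse proportion to [second substrate], and the apparent order in second substrate is the share of the round spent waiting. Charge the whole stretch to waiting. These scattered readings then give about 12.0 s of waiting at [second substrate] as charged, so my own rough upper figure for the order in second substrate at 5.0 % conversion is 0.112.

The forecast gives 1 (0.93 to 1.02) in free enzyme and 0.1 (0.02 to 0.3) in second substrate, calling the enzyme “close to saturated in the second substrate”. Its value for second substrate lies close to my figure, but both come from the same readings, so this is no check, and mine is meant as an upper figure.

    starting material + free enzyme ⇌ first complex (K = 14.0 /M, k = 1.70 × 10⁵ /M/h)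
    first complex ⇌ loaded enzyme + first product (K = 0.270 M, k = 100 /h)
    second substrate + loaded enzyme ⇌ second complex (K = 260 /M, k = 2.80 × 10⁵ /M/h)
    second complex → free enzyme + target (k = 3700 /h)
    free enzyme ⇌ dormant form (K = 0.580, k = 0.220 /h)

This flask gives 1.1 in free enzyme and 0.0085 in second substrate, lower than the forecast by a factor of 11.8. Loaded enzyme takes up second substrate as charged at 1.7 × 10⁵ /d, which is one uptake in 0.514 s. Set against the round time read as 1.98 min, that uptake is a share of 0.00433, about half of the order found.

The runs are calculated with made-up constants.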